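Target is the product, and the question is what share it holds in target plus side product at the end of each flask.

| flask | substrate | partner | remark | time |
|---|---|---|---|---|
| birch | 0.30 M | 0.33 M | run made earlier |  |
| maple | 0.20 M | 0.33 M | run made earlier |  |
| larch | 0.45 M | 0.33 M | run made earlier |  |
| green | 0.30 M | 0.330 M (fed, over 40 h) | all else is in the flask from the start; the feed brings no volume worth counting | 2.5 d |
| teal | 0.30 M (fed, over 40 h) | 0.330 M | all else is in the flask from the start; the feed brings no volume worth counting | 2.5 d |
| grey | 0.30 M | 0.330 M | everything together at the start | 2.5 d |

birch run (percent of the substrate charged)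

| time / h | target / % | side product / % |
|---|---|---|
| 3.00 | 6.6 | 8.8 |
| 6.00 | 17.5 | 15.7 |
| 15.0 | 41.6 | 16.0 |
| 40.0 | 66.1 | 15.5 |

maple run (percent of the substrate charged)

| time / d | target / % | side product / % |
|---|---|---|
| 0.625 | 45.7 | 11.7 |
| 1.25 | 67.0 | 10.2 |
| 2.08 | 79.2 | 9.8 |
| 2.50 | 81.4 | 12.8 |

larch run (percent of the substrate charged)

| time / d | target / % | side product / % |
|---|---|---|
| 0.333 | 23.2 | 20.0 |
| 0.833 | 44.4 | 21.5 |
| 1.67 | 55.2 | 19.9 |
| 2.50 | 62.7 | 22.0 |

(each reading ± 1 percentage point)

1. which flask leads in share of target in target plus side product ("all alike" within 1.5 percentage points) (green / teal / grey / all alike)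
2. share of target in target plus side product at the end, green
3. share of target in target plus side product at the end, teal
4. share of target in target plus side product at the end, grey

- a species is counted by the substrate in it: one side product counts as two

*What do the earlier runs show of side product?* In birch it reads 15.7 % at 6.00 h and 15.5 % at 40.0 h, while target keeps climbing. Its percentage also rises with the charge: 12.8 % in maple and 22.0 % in larch, both at 2.50 d.

*Your picture?* Substrate turns first-order into an unseen intermediate, which takes partner to target or a second substrate to side product.

*Give me one quantity.* The exposure coefficient g = 0.517 M⁻¹, the chance per molar of mean [intermediate] that a substrate is lost while it lives. Side product then takes twice that chance times the mean [intermediate]. With substrate charged at once, [intermediate] climbs from zero towards the charge; I take its mean while substrate lasts as half the charge, and the lost fraction is then g times the charge. That is how I read g from birch; larch reads 0.489 M⁻¹.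

*And teal, where the mean is not half the charge?* In teal, substrate enters at 0.00750 M h⁻¹. Birch's remainder, charge less target and side product, decays between 15.0 h and 40.0 h, and its decay rate divided by the mean [partner] of that stretch reads 0.198 M⁻¹ h⁻¹. At charged [partner] this is a pseudo-first-order clearance with time constant 15.3 h. The first-order rise over the feed has mean [intermediate] 0.0740 M. So teal loses 7.65 %, and its share, once intermediate has cleared, is 92.3 %. This reckoning holds [partner] at 0.330 M, but [partner] falls as target forms; I take the loss as a low estimate.

The forecast names teal: green 78 %, teal 90 %, grey 82 %, on the ground that substrate stays low in teal, “so side is about 8%”. My figure for teal is a share after clearance; the forecast's is for the end.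

The flasks give teal in the lead: green 78.9 %, teal 86.8 %, grey 82.5 %.

    substrate → intermediate (k = 0.00620 min⁻¹)
    partner + intermediate → target (k = 0.00360 M⁻¹ min⁻¹)
    substrate + intermediate → side product (k = 0.00470 M⁻¹ min⁻¹)

At 2.50 d teal still holds 22.2 % intermediate beside 67.6 % target and 10.2 % side product. My share after clearance, 92.3 %, belongs to a later time, and at 25.0 d teal stands at 89.8 %.

Take a neighbour like green but charged with 0.75 M substrate: g times the charge gives 38.8 % side product. The computed flask holds 33.6 % side product and 38.8 % target, a share of 53.6 %.

The numbers in the tables come from a simulation for substances that don't exist, and the scatter is random.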